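## Structural features

The target is a chroman-4-one: benzene ring A is fused through C4a–C8a to the dihydropyranone ring B (O1, C2, C3, C4). C2 is the only stereocentre. It is a fully substituted ether carbon of (R) configuration carrying CH3, O1, C3H2 and a 4-hydroxy-4-methylpentyl chain, and it has no stereogenic neighbour, so the stereochemical task is absolute configuration at one quaternary C–O centre. Ring A carries the C4 carbonyl at C4a, O1 at C8a, a hydroxyl at C6 and bromine at C7; its two hydrogens (C5, C8) are para to each other. Several groups are fragile:

- the β-aryloxy ketone, where base can deprotonate C3, expel O1 and re-close ring B as the racemate;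
- the aryl bromide, which is sensitive to hydrogenolysis, zerovalent palladium and lithium reagents;
- the tertiary side-chain alcohol, which ionises in strong acid;
- the electron-rich para-alkoxyphenol, which is easily oxidised.

The real difficulties are an enantiopure quaternary carbinol ether β to a ketone, and a bromine that must sit at C7 and not at C5. The key step uses two facts. C2 with its methyl group, its oxygen, C3 and the first chain carbon is the carbinol carbon of (R)-linalool, whose vinyl group becomes C3–C4. C8a lies ortho to the C4 carbonyl (and meta to the C7 bromine), so a fluoride there can be displaced by the C2 oxygen.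

## Logic of the disconnections

16 ⇒ 15. The phenolic O–H is traced back to an O–Si bond. The phenol is freed last because a para-oxido group would switch off the ring closure, and because the free phenol is the most oxidisable form. A silyl ether is chosen so that the last step is a buffered fluoride treatment, not a hydrogenolysis (C–Br) or a strong acid (side-chain carbinol). The forward step must cleave O–Si without free base.

15 ⇒ 14. The C–O bond of the side-chain tertiary alcohol is cut back to the trisubstituted alkene. This keeps a second tertiary alkoxide out of the key step and lets 4 deliver the whole chain. The forward step must hydrate with Markovnikov sense without touching C–Br or the ketone.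

14 ⇒ 12 (through 13). The O1–C8a bond is cut, which opens ring B. This is the strategic cut: it turns the quaternary ether stereocentre into a tertiary carbinol whose configuration is never touched. The forward step needs the alkoxide to substitute fluoride faster than it fragments. For that reason the bromine is already on the ring in 12, meta to the fluoride; there it speeds the displacement, and no late bromination with a C5/C7 choice is needed.

12 ⇒ 10 + 11 (from 3 and 9). The C4–C4a bond is cut between an aryl-metal and an N-methoxy-N-methyl amide. The amide gives the ketone directly, so neither a β-hydroxy aldehyde nor a benzylic alcohol oxidation is needed, and the ketone appears only on acidic work-up. The forward step needs one of two C–Br bonds in 3 to be metallated selectively.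

3 ⇒ 2 ⇒ 1. The O–Si bond and then the C–Br bond ortho to the hydroxyl are cut. Bromination is placed on the simplest possible substrate, where the para position is blocked by fluorine and one ortho position is crowded. The bulky, non-chelating silyl ether then tells the two bromines apart for the exchange.

9 ⇒ 8 ⇒ 6 ⇒ 4. The amide C–N bond, the oxidation level of C1 and the C1–O bond are removed in turn, arriving at the vinyl group of 4. The gain is that every carbon of ring B except C4a and C8a, the stereocentre and the whole side chain come from one commercial terpene alcohol. The forward steps must distinguish the vinyl from the trisubstituted alkene and oxidise C1 without dehydrating the tertiary carbinol.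

## Other disconnections considered

Alternative 1: The cut is C3=C4. The aryl ether diene A2 (a tertiary allylic aryl ether carrying a 1-silyloxyvinyl group on the future C4a) would be closed by the second-generation Grubbs catalyst to the cyclic silyl enol ether A1, which hydrolyses to the chromanone.

- In its favour: the closure is neutral and catalytic, so neither retro-aldol cleavage nor base-induced opening of ring B can occur; on mildness of the ring closure it is the better plan. It uses the same carbinol of 4 and carries the bromine from the start, so it is the equal of the chosen plan on origin of configuration and on bromine placement.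
- Against it: the difficulty is moved to A2. Its O1–C8a bond would need an intermolecular arylation of a hindered tertiary allylic alkoxide by a fluoroarene whose activating acetyl group is enolisable. The metathesis joins a vinyl group on a fully substituted carbon to a 1,1-disubstituted electron-rich enol ether, a slow pairing. The distal alkene must be hydrated and silylated first so that it does not take part.
- Comparison: three silyl groups and roughly two to three more steps than the chosen route.

Alternative 2: The cut is O1–C2 together with C1'–C2' of the chain. Phenol A4 would undergo enantioselective oxypalladation with Pd(OCOCF3)2 and a chiral binaphthyl bis(oxazoline); the resulting alkylpalladium, which has no β-hydrogen, is captured by the enone A5 to give chromane A3, and a quinone returns zerovalent palladium to divalent palladium.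

- In its favour: it is catalytic and asymmetric, makes two bonds in one step, and is independent of the optical purity of a natural terpene. On these points it is better than the chosen plan.
- Against it: C4 must be carried as a silyl-protected carbinol, a second stereocentre that either matches or mismatches the ligand. The C–Br bond meets zerovalent palladium in every turnover. Selectivity for this substitution pattern is unknown.
- Comparison: after the key step the enone must be reduced without hydrogenolysis of C–Br, a methyl group added, and C4 deprotected and oxidised, with two protecting groups removed. That is at least four steps more than the chosen route.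

Alternative 3: The cut is C2–C3. Diazoketone A7 would be decomposed by Rh2(OAc)4 and the carbenoid carbon would insert into the ether methine C–H with retention, giving chromanone A6.

- In its favour: the stereocentre is set as a secondary carbinol ether, which is far easier to make than a tertiary one. The insertion is stereoretentive and base-free, so on stereochemical security of the ring closure it is the equal of, or better than, the chosen plan. Bromine and the hydrated chain are in place.
- Against it: an acceptor-only divalent rhodium carbenoid ortho to an ether oxygen meets the oxygen lone pair before the C–H bond. Oxonium ylide formation and a Stevens-type shift to a benzofuranone are the expected main course, with cyclopropanation of ring A and Wolff rearrangement as further side reactions.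
- Comparison: the step count is similar to or higher than the chosen route, and the key step is much less certain.

Key step: step 7

Assumption: (R)-(−)-linalool is used at the optical purity in which it is sold; no bond to its carbinol carbon is broken, so the enantiomeric purity of 16 is expected to equal that of the linalool.

## Route

Step 1
Reactants: 1 3-bromo-4-fluorophenol
Product: 2 2,5-dibromo-4-fluorophenol
Conditions: NBS (1.0 equiv), i-Pr2NH (0.1 equiv), CH2Cl2, 0 °C
Reagents that add atoms: N-bromosuccinimide, O=C1CCC(=O)N1Br
Why: Amine-mediated electrophilic ortho-bromination of a phenol; the para position is blocked by fluorine and the ortho site between OH and Br is crowded, so bromine should enter the other ortho position, para to the existing bromine.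

Step 2
Reactants: 2 2,5-dibromo-4-fluorophenol
Product: 3 (2,5-dibromo-4-fluorophenoxy)triisopropylsilane
Conditions: TIPSCl, imidazole, DMF, rt
Reagents that add atoms: chlorotriisopropylsilane, CC(C)[Si](Cl)(C(C)C)C(C)C
Why: Standard O-silylation of a phenol; the bulky, non-chelating silyl ether shields its ortho bromine in step 6, tolerates magnesium reagents and amide bases, and is removed by fluoride at the end.

Step 3
Reactants: 4 (R)-linalool
Product: 6 (R)-3,7-dimethyloct-6-ene-1,3-diol, via alkylborane 5 (not isolated)
Conditions: 9-BBN (2.2 equiv), THF, 0 °C → rt; then NaOH, H2O2, H2O, 0 °C → rt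
Reagents that add atoms: hydrogen peroxide, OO
Why: Hydroboration–oxidation; 9-BBN reacts with the monosubstituted vinyl group far faster than with the trisubstituted alkene and places boron on the terminal carbon. The carbinol carbon is not involved, so its configuration is kept.

Step 4
Reactants: 6 (R)-3,7-dimethyloct-6-ene-1,3-diol
Product: 8 (R)-3-hydroxy-3,7-dimethyloct-6-enoic acid, via hydroxy aldehyde 7 (not isolated)
Conditions: TEMPO (0.2 equiv), PhI(OAc)2 (2.4 equiv), MeCN/H2O (1:1), 0 °C → rt
Reagents that add atoms: water, O
Why: Oxoammonium-catalysed oxidation of the primary alcohol through the aldehyde hydrate to the acid; the tertiary alcohol cannot be oxidised and the trisubstituted alkene is tolerated by this oxidant.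

Step 5
Reactants: 8 (R)-3-hydroxy-3,7-dimethyloct-6-enoic acid
Product: 9 (R)-3-hydroxy-N-methoxy-N,3,7-trimethyloct-6-enamide
Conditions: MeNHOMe·HCl, EDC·HCl, HOBt, N-methylmorpholine, CH2Cl2, 0 °C → rt
Reagents that add atoms: N,O-dimethylhydroxylamine hydrochloride, CNOC.Cl
Why: Carbodiimide amide coupling to the Weinreb amide; the hindered tertiary hydroxyl is not acylated under these conditions.

Step 6
Reactants: 9 (R)-3-hydroxy-N-methoxy-N,3,7-trimethyloct-6-enamide; 3 (2,5-dibromo-4-fluorophenoxy)triisopropylsilane
Product: 12 (R)-1-[4-bromo-2-fluoro-5-(triisopropylsilyloxy)phenyl]-3-hydroxy-3,7-dimethyloct-6-en-1-one, via arylmagnesium chloride 10 (not isolated), via chloromagnesium alkoxide 11 (not isolated)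
Conditions: 3 (1.3 equiv), i-PrMgCl·LiCl (1.25 equiv), THF, −20 °C; 9, i-PrMgCl (1.0 equiv), THF, −20 °C; combine, −20 → 0 °C; 1 M HCl, 0 °C
Reagents that add atoms: none
Why: Bromine–magnesium exchange should take place at the C–Br bond flanked by fluorine (inductively stabilised aryl anion) and not at the one shielded by the silyl ether. Weinreb ketone synthesis: the aryl Grignard reagent adds to the amide to give a stable magnesium chelate that releases the ketone only on acidic work-up, so neither over-addition nor a free aldolate arises.

Step 7
Reactants: 12 (R)-1-[4-bromo-2-fluoro-5-(triisopropylsilyloxy)phenyl]-3-hydroxy-3,7-dimethyloct-6-en-1-one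
Product: 14 (R)-7-bromo-2-methyl-2-(4-methylpent-3-en-1-yl)-6-(triisopropylsilyloxy)chroman-4-one, via sodium alkoxide 13 (not isolated)
Conditions: NaN(SiMe3)2 (1.0 equiv, slow addition), 15-crown-5 (1.1 equiv), THF (0.01 M), −78 → −30 °C; then AcOH
Reagents that add atoms: none
Why: Deprotonation of the tertiary hydroxyl gives alkoxide 13, which adds to the fluorine-bearing carbon (future C8a) to form a Meisenheimer σ-complex whose charge is taken up by the ortho C4 carbonyl and, inductively, by the bromine meta to the site of attack; loss of fluoride as insoluble NaF restores ring A and forms O1–C8a. The closest known reaction type is the intramolecular nucleophilic aromatic substitution of 2-fluoroaryl ketones by tethered oxygen nucleophiles that closes chroman-4-ones and chromones. Ring B closes as a six-membered ring by addition–elimination at an sp2 carbon: the breaking C–F bond is exocyclic, while the accepting C8a=C4a–C4=O unit lies inside the new ring, so the addition has the geometry of a 6-endo-trig oxa-Michael closure onto a vinylogous acyl fluoride. No stereocentre is created; C2 keeps the configuration of 4 because no bond to the carbinol carbon is broken. The selectivity needed is ipso-substitution ahead of retro-aldol cleavage of the bond between the carbinol carbon and its neighbouring CH2; the doubly activated C–F bond, the crown ether (which removes the sodium ion that would hold alkoxide and carbonyl oxygen in the chelate through which fragmentation runs) and the low temperature (fragmentation gains entropy, cyclisation does not) are meant to secure it. Bromide, para to the carbonyl, is a far poorer nucleofuge than fluoride and cannot be reached by the tethered oxygen. The single equivalent of base ends as NaF, which is inert to the aryl silyl ether and to C3–H, so the product is not left with base that could open ring B and racemise C2.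

Step 8
Reactants: 14 (R)-7-bromo-2-methyl-2-(4-methylpent-3-en-1-yl)-6-(triisopropylsilyloxy)chroman-4-one
Product: 15 (R)-7-bromo-2-(4-hydroxy-4-methylpentyl)-2-methyl-6-(triisopropylsilyloxy)chroman-4-one
Conditions: Co(acac)2 (0.2 equiv), PhSiH3 (2.5 equiv), O2 (1 atm), THF, rt
Reagents that add atoms: dioxygen, O=O
Why: Mukaiyama hydration; hydrogen-atom transfer from a cobalt hydride to the trisubstituted alkene gives the tertiary radical, which is trapped by O2 and reduced to the Markovnikov alcohol. Aryl bromide, ketone and silyl ether are inert to these radical conditions, and the new carbinol carbon bears two methyl groups, so no stereocentre arises.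

Step 9
Reactants: 15 (R)-7-bromo-2-(4-hydroxy-4-methylpentyl)-2-methyl-6-(triisopropylsilyloxy)chroman-4-one
Product: 16 (R)-7-bromo-6-hydroxy-2-(4-hydroxy-4-methylpentyl)-2-methylchroman-4-one
Conditions: Bu4NF (1.1 equiv), AcOH (1.2 equiv), THF, 0 °C
Reagents that add atoms: none
Why: Fluoride cleavage of the aryl silyl ether; acetic acid protonates the phenoxide as it forms, so no base is available to open ring B by β-elimination, and C–Br, ketone and tertiary alcohol are untouched.

## Compound list

1 | 3-bromo-4-fluorophenol | Oc1ccc(F)c(Br)c1 | starting material
2 | 2,5-dibromo-4-fluorophenol | Oc1cc(Br)c(F)cc1Br | intermediate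
3 | (2,5-dibromo-4-fluorophenoxy)triisopropylsilane | CC(C)[Si](Oc1cc(Br)c(F)cc1Br)(C(C)C)C(C)C | intermediate
4 | (R)-linalool, (3R)-3,7-dimethylocta-1,6-dien-3-ol | C=C[C@](C)(O)CCC=C(C)C | starting material
5 | 9-[(3S)-3-hydroxy-3,7-dimethyloct-6-en-1-yl]-9-borabicyclo[3.3.1]nonane (not isolated; same geometry as 4, the descriptor changes only because boron lowers the rank of the C1–C2 branch) | CC(C)=CCC[C@@](C)(O)CCB1C2CCCC1CCC2 | intermediate
6 | (R)-3,7-dimethyloct-6-ene-1,3-diol | CC(C)=CCC[C@@](C)(O)CCO | intermediate
7 | (R)-3-hydroxy-3,7-dimethyloct-6-enal (not isolated) | CC(C)=CCC[C@@](C)(O)CC=O | intermediate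
8 | (R)-3-hydroxy-3,7-dimethyloct-6-enoic acid | CC(C)=CCC[C@@](C)(O)CC(=O)O | intermediate
9 | (R)-3-hydroxy-N-methoxy-N,3,7-trimethyloct-6-enamide | CC(C)=CCC[C@@](C)(O)CC(=O)N(C)OC | intermediate
10 | [4-bromo-2-fluoro-5-(triisopropylsilyloxy)phenyl]magnesium chloride, as its LiCl complex (not isolated) | Cl[Mg]c1cc(O[Si](C(C)C)(C(C)C)C(C)C)c(Br)cc1F | intermediate
11 | chloromagnesium (3R)-1-[methoxy(methyl)amino]-3,7-dimethyl-1-oxooct-6-en-3-olate (not isolated) | CC(C)=CCC[C@@](C)(O[Mg]Cl)CC(=O)N(C)OC | intermediate
12 | (R)-1-[4-bromo-2-fluoro-5-(triisopropylsilyloxy)phenyl]-3-hydroxy-3,7-dimethyloct-6-en-1-one | CC(C)=CCC[C@@](C)(O)CC(=O)c1cc(O[Si](C(C)C)(C(C)C)C(C)C)c(Br)cc1F | intermediate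
13 | sodium (3R)-1-[4-bromo-2-fluoro-5-(triisopropylsilyloxy)phenyl]-3,7-dimethyl-1-oxooct-6-en-3-olate (not isolated) | CC(C)=CCC[C@@](C)([O-])CC(=O)c1cc(O[Si](C(C)C)(C(C)C)C(C)C)c(Br)cc1F.[Na+] | intermediate
14 | (R)-7-bromo-2-methyl-2-(4-methylpent-3-en-1-yl)-6-(triisopropylsilyloxy)chroman-4-one | CC(C)=CCC[C@]1(C)CC(=O)c2cc(O[Si](C(C)C)(C(C)C)C(C)C)c(Br)cc2O1 | intermediate
15 | (R)-7-bromo-2-(4-hydroxy-4-methylpentyl)-2-methyl-6-(triisopropylsilyloxy)chroman-4-one | CC(C)(O)CCC[C@]1(C)CC(=O)c2cc(O[Si](C(C)C)(C(C)C)C(C)C)c(Br)cc2O1 | intermediate
16 | (R)-7-bromo-6-hydroxy-2-(4-hydroxy-4-methylpentyl)-2-methylchroman-4-one | CC(C)(O)CCC[C@]1(C)CC(=O)c2cc(O)c(Br)cc2O1 | target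

## Step count and least certain steps

Total: 9 steps. Longest linear sequence: 7 steps (steps 3 to 9, from 4); the aryl branch (steps 1 and 2) joins at step 6.

Step 7 (key step). The most likely failure is that the alkoxide fragments by retro-aldol cleavage before it substitutes fluoride, because a tertiary aldolate of a ketone is thermodynamically poised to break apart. A second, slower danger is proton transfer from C3–H of the product to alkoxide not yet cyclised, followed by opening and racemic re-closure of ring B. The fallback raises the rate of substitution by changing the substituent para to the fluoride from an electron-releasing silyloxy group to an electron-withdrawing acyloxy group. It sets out from 12. Buffered desilylation (Bu4NF, AcOH) gives (R)-1-(4-bromo-2-fluoro-5-hydroxyphenyl)-3-hydroxy-3,7-dimethyloct-6-en-1-one F1. Selective acylation of the phenol (pivaloyl chloride, Et3N, 0 °C) gives 2-bromo-4-fluoro-5-[(R)-3-hydroxy-3,7-dimethyloct-6-enoyl]phenyl pivalate F2. Ring closure under the conditions of step 7 should give (R)-7-bromo-2-methyl-2-(4-methylpent-3-en-1-yl)-4-oxochroman-6-yl pivalate F3. Mukaiyama hydration as in step 8 gives (R)-7-bromo-2-(4-hydroxy-4-methylpentyl)-2-methyl-4-oxochroman-6-yl pivalate F4. Methanolysis of the aryl ester (K2CO3, MeOH, 0 °C) returns to the route at 16.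

Step 6. The most likely failure is slow acylation: the aryl Grignard reagent is deactivated by fluorine and bromine and the amide already carries a magnesium alkoxide, so on warming the reagent may decompose by loss of magnesium halide fluoride to an aryne before it adds. Incomplete discrimination between the two C–Br bonds is the lesser concern. The fallback replaces the amide by the more electrophilic aldehyde. It sets out from 6. Parikh–Doering oxidation (SO3·pyridine, DMSO, i-Pr2NEt, 0 °C) gives 7, this time isolated. Addition of 10 (2.1 equiv, −40 °C; the first equivalent takes the hydroxyl proton) gives (3R)-1-[4-bromo-2-fluoro-5-(triisopropylsilyloxy)phenyl]-3,7-dimethyloct-6-ene-1,3-diol F5 as both C1 epimers. Oxidation of the benzylic alcohol with MnO2 (CH2Cl2, rt) returns to the route at 12.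

Step 4. The most likely failure is dehydration of the intermediate β-hydroxy aldehyde to the conjugated enal under the acetic acid that the oxidant releases, or attack of the iodine reagent on the electron-rich alkene, so that oxidation stops short of the acid. The fallback separates the two oxidation stages and changes the oxidant for each. It sets out from 6: Parikh–Doering oxidation to 7, isolated cold, then chlorite oxidation (NaClO2, NaH2PO4, 2-methyl-2-butene, t-BuOH/H2O), in which the scavenger also protects the alkene, returning to the route at 8. No new compound arises.

## Further compounds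

F1 | step 7 | (R)-1-(4-bromo-2-fluoro-5-hydroxyphenyl)-3-hydroxy-3,7-dimethyloct-6-en-1-one | CC(C)=CCC[C@@](C)(O)CC(=O)c1cc(O)c(Br)cc1F
F2 | step 7 | 2-bromo-4-fluoro-5-[(R)-3-hydroxy-3,7-dimethyloct-6-enoyl]phenyl pivalate | CC(C)=CCC[C@@](C)(O)CC(=O)c1cc(OC(=O)C(C)(C)C)c(Br)cc1F
F3 | step 7 | (R)-7-bromo-2-methyl-2-(4-methylpent-3-en-1-yl)-4-oxochroman-6-yl pivalate | CC(C)=CCC[C@]1(C)CC(=O)c2cc(OC(=O)C(C)(C)C)c(Br)cc2O1
F4 | step 7 | (R)-7-bromo-2-(4-hydroxy-4-methylpentyl)-2-methyl-4-oxochroman-6-yl pivalate | CC(C)(O)CCC[C@]1(C)CC(=O)c2cc(OC(=O)C(C)(C)C)c(Br)cc2O1
F5 | step 6 | (3R)-1-[4-bromo-2-fluoro-5-(triisopropylsilyloxy)phenyl]-3,7-dimethyloct-6-ene-1,3-diol, both C1 epimers | CC(C)=CCC[C@@](C)(O)CC(O)c1cc(O[Si](C(C)C)(C(C)C)C(C)C)c(Br)cc1F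
F0 | step 4 | none | none
A1 | alternative 1 | (R)-7-bromo-4,6-bis(tert-butyldimethylsilyloxy)-2-methyl-2-[4-methyl-4-(tert-butyldimethylsilyloxy)pentyl]-2H-chromene | CC(C)(O[Si](C)(C)C(C)(C)C)CCC[C@]1(C)C=C(O[Si](C)(C)C(C)(C)C)c2cc(O[Si](C)(C)C(C)(C)C)c(Br)cc2O1
A2 | alternative 1 | tert-butyl{[1-(4-bromo-5-(tert-butyldimethylsilyloxy)-2-{[(3R)-7-(tert-butyldimethylsilyloxy)-3,7-dimethyloct-1-en-3-yl]oxy}phenyl)ethenyl]oxy}dimethylsilane | C=C[C@@](C)(CCCC(C)(C)O[Si](C)(C)C(C)(C)C)Oc1cc(Br)c(O[Si](C)(C)C(C)(C)C)cc1C(=C)O[Si](C)(C)C(C)(C)C
A3 | alternative 2 | (2R,4S)-7-bromo-4-(tert-butyldimethylsilyloxy)-6-(methoxymethoxy)-2-methyl-2-[(E)-4-oxopent-2-enyl]chromane | CC(=O)/C=C/C[C@]1(C)C[C@H](O[Si](C)(C)C(C)(C)C)c2cc(OCOC)c(Br)cc2O1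
A4 | alternative 2 | (S)-5-bromo-2-[1-(tert-butyldimethylsilyloxy)-3-methylbut-3-en-1-yl]-4-(methoxymethoxy)phenol | C=C(C)C[C@H](O[Si](C)(C)C(C)(C)C)c1cc(OCOC)c(Br)cc1O
A5 | alternative 2 | but-3-en-2-one | C=CC(C)=O
A6 | alternative 3 | (R)-7-bromo-6-(tert-butyldimethylsilyloxy)-2-methyl-2-[4-methyl-4-(triethylsilyloxy)pentyl]chroman-4-one | CC(C)(O[Si](CC)(CC)CC)CCC[C@]1(C)CC(=O)c2cc(O[Si](C)(C)C(C)(C)C)c(Br)cc2O1
A7 | alternative 3 | 1-[4-bromo-5-(tert-butyldimethylsilyloxy)-2-{[(2R)-6-methyl-6-(triethylsilyloxy)heptan-2-yl]oxy}phenyl]-2-diazoethan-1-one | CC(C)(O[Si](CC)(CC)CC)CCC[C@@H](C)Oc1cc(Br)c(O[Si](C)(C)C(C)(C)C)cc1C(=O)C=[N+]=[N-]
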